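**Plan**

- Numbering used: chain C13–C14(C24HO)=C15–C16–C17(OH)–C18(C21)–C19–C20; the anhydride ring is C18–C19–C20–O–C21.
- Retrosynthetic cuts, in order: the anhydride C–O bond (back to a 1,2-diacid held as di-tert-butyl ester), C16–H (back to the C16–O bond of an oxirane), C14=C15 (Wittig), the oxirane C16–O/C17–O pair (epoxidation of C16=C17), C17–C18 (alkenyl conjugate addition to a fumarate), and C12–C13/C14–C24 in the ylide arm.
- Enabling feature: C17 is the only oxygen-bearing stereocentre and lies δ to the formyl carbon C24. C15–C16–C17 are therefore a masked 2,3-epoxy alcohol, and once C14=C15 is conjugated to C24 the C16–O bond is allylic and can be replaced by hydrogen.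
- Forward order: C17–C18 is made first, then the oxirane (the only ring formed in the key step), then the chain is joined at C14=C15, the oxirane is opened at C16, and the anhydride ring is closed last but one.
- Stereochemistry: C18 from a chiral diene–rhodium catalyst, C17 (and the temporary C16) from L-(+)-diethyl tartrate on titanium, the enal geometry from a stabilised ylide, and the chain alkenes from (2E,6E)-farnesyl bromide.

Key step: step 3

Assumption: the (1R,4R) antipode of 2,5-dibenzylbicyclo[2.2.1]hepta-2,5-diene is taken to give the S configuration at C18 in step 1; if the first run shows the opposite sense, the (1S,4S) ligand is used with no other change.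

**Step 1**
Reactants: 1 di-tert-butyl fumarate; 2 (E)-3-(tert-butyldimethylsilyloxy)prop-1-enylboronic acid pinacol ester
Product: 3 di-tert-butyl (S)-2-[(E)-3-(tert-butyldimethylsilyloxy)prop-1-en-1-yl]butanedioate
Conditions: [RhCl(C2H4)2]2 (2.5 mol%), (1R,4R)-2,5-dibenzylbicyclo[2.2.1]hepta-2,5-diene (5.5 mol%), KOH (0.3 equiv), 1,4-dioxane/H2O 10:1, 40 °C
Reagents that add atoms: none
Why: Hayashi–Miyaura conjugate addition, in which the alkenyl group passes from boron to monovalent rhodium, inserts the fumarate C=C and the rhodium enolate is protonated by water; the C2-symmetric diene ligand selects one enantioface of the symmetric acceptor and so sets C18, and tert-butyl fumarate is the ester class for which diene–rhodium catalysts are established.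

**Step 2**
Reactants: 3 di-tert-butyl (S)-2-[(E)-3-(tert-butyldimethylsilyloxy)prop-1-en-1-yl]butanedioate
Product: 4 di-tert-butyl (S)-2-[(E)-3-hydroxyprop-1-en-1-yl]butanedioate
Conditions: HF·pyridine, pyridine, THF, 0 °C to rt
Reagents that add atoms: none
Why: Fluoride cleavage of the primary silyl ether under weakly acidic conditions leaves the tert-butyl esters, the E-alkene and the allylic, ester-activated C18–H untouched.

**Step 3**
Reactants: 4 di-tert-butyl (S)-2-[(E)-3-hydroxyprop-1-en-1-yl]butanedioate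
Product: 5 di-tert-butyl (S)-2-[(2S,3S)-3-(hydroxymethyl)oxiran-2-yl]butanedioate
Conditions: Ti(OiPr)4 (10 mol%), L-(+)-diethyl tartrate (12 mol%), t-BuOOH (2 equiv, anhydrous), 4 Å MS, CH2Cl2, −20 °C; aq. tartaric acid work-up
Reagents that add atoms: tert-butyl hydroperoxide, CC(C)(C)OO
Why: The C15 alkoxide of 4 and the hydroperoxide exchange onto the dimeric tetravalent titanium–tartrate complex, and the bound peroxide transfers its distal oxygen to C16=C17 in one concerted, suprafacial step, so the C16–O and C17–O bonds form together (Sharpless asymmetric epoxidation of an E-disubstituted primary allylic alcohol, its best substrate class). The oxirane, the only ring formed, closes by this single oxygen-atom transfer with retention of the alkene geometry, hence trans. C16 and C17 are both set by the L-(+)-tartrate ligand, which directs oxygen to the face giving the (2S,3S)-epoxy alcohol, while C18 is untouched. The step needs reagent control over any facial bias from the neighbouring C18 and must leave the new oxirane unopened; both rest on the free C15 hydroxyl, which anchors the substrate to titanium, and on the tert-butyl esters, which are poor ligands and poor nucleophiles at −20 °C.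

**Step 4**
Reactants: 6 (2E,6E)-farnesyl bromide
Product: 7 tert-butyl (4E,8E)-5,9,13-trimethyltetradeca-4,8,12-trienoate
Conditions: LiN(iPr)2, tert-butyl acetate, THF, −78 °C; then 6, −78 to 0 °C
Reagents that add atoms: tert-butyl acetate, CC(=O)OC(C)(C)C
Why: SN2 alkylation of the lithium ester enolate at the primary allylic bromide adds C13 and C14 without disturbing the E-alkenes.

**Step 5**
Reactants: 7 tert-butyl (4E,8E)-5,9,13-trimethyltetradeca-4,8,12-trienoate
Product: 8 (4E,8E)-5,9,13-trimethyltetradeca-4,8,12-trien-1-ol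
Conditions: LiAlH4, Et2O, 0 °C to rt
Reagents that add atoms: none
Why: Hydride reduction of the ester to the primary alcohol; isolated trisubstituted alkenes are inert to LiAlH4.

**Step 6**
Reactants: 8 (4E,8E)-5,9,13-trimethyltetradeca-4,8,12-trien-1-ol
Product: 9 (6E,10E)-14-iodo-2,6,10-trimethyltetradeca-2,6,10-triene
Conditions: I2, PPh3, imidazole, CH2Cl2, 0 °C to rt
Reagents that add atoms: iodine, II
Why: Appel-type iodination of a primary alcohol through its alkoxyphosphonium salt proceeds under neutral conditions that spare the polyene.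

**Step 7**
Reactants: 9 (6E,10E)-14-iodo-2,6,10-trimethyltetradeca-2,6,10-triene
Product: 10 [(4E,8E)-5,9,13-trimethyltetradeca-4,8,12-trien-1-yl]triphenylphosphonium iodide
Conditions: PPh3, MeCN, reflux
Reagents that add atoms: triphenylphosphine, c1ccc(cc1)P(c1ccccc1)c1ccccc1
Why: SN2 quaternisation of triphenylphosphine by an unhindered primary iodide.

**Step 8**
Reactants: 10 [(4E,8E)-5,9,13-trimethyltetradeca-4,8,12-trien-1-yl]triphenylphosphonium iodide
Product: 12 (5E,9E)-6,10,14-trimethyl-2-(triphenyl-λ5-phosphanylidene)pentadeca-5,9,13-trienal, via non-stabilised ylide 11 (not isolated)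
Conditions: NaN(SiMe3)2 (1.1 equiv), THF, 0 °C; then HCO2Et, −78 °C to rt
Reagents that add atoms: ethyl formate, CCOC=O
Why: Deprotonation gives the alkylidene phosphorane, which is C-formylated by ethyl formate (acylation of a phosphorus ylide), and the ethoxide released removes the remaining acidic proton to leave the formyl-stabilised ylide carrying C14 and C24.

**Step 9**
Reactants: 5 di-tert-butyl (S)-2-[(2S,3S)-3-(hydroxymethyl)oxiran-2-yl]butanedioate; 12 (5E,9E)-6,10,14-trimethyl-2-(triphenyl-λ5-phosphanylidene)pentadeca-5,9,13-trienal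
Product: 14 di-tert-butyl (S)-2-{(2S,3S)-3-[(1E,5E,9E)-2-formyl-6,10,14-trimethylpentadeca-1,5,9,13-tetraen-1-yl]oxiran-2-yl}butanedioate, via epoxy aldehyde 13 (not isolated)
Conditions: Dess–Martin periodinane, NaHCO3, CH2Cl2, 0 °C to rt; filter, concentrate; then 12, toluene, 50 °C
Reagents that add atoms: none
Why: Bicarbonate-buffered Dess–Martin oxidation gives the epoxy aldehyde without base-induced opening of the β,γ-epoxy ester, and the weakly basic formyl-stabilised ylide then olefinates only this more electrophilic aldehyde (Wittig reaction) to form C14=C15 as the E-enal, the normal outcome for stabilised α-substituted ylides.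

**Step 10**
Reactants: 14 di-tert-butyl (S)-2-{(2S,3S)-3-[(1E,5E,9E)-2-formyl-6,10,14-trimethylpentadeca-1,5,9,13-tetraen-1-yl]oxiran-2-yl}butanedioate
Product: 15 di-tert-butyl (S)-2-[(1R,3E,7E,11E)-4-formyl-1-hydroxy-8,12,16-trimethylheptadeca-3,7,11,15-tetraen-1-yl]butanedioate
Conditions: Pd2(dba)3·CHCl3 (5 mol%), n-Bu3P (10 mol%), HCO2H (5 equiv), Et3N (2 equiv), 1,4-dioxane, rt
Reagents that add atoms: none
Why: Tsuji hydrogenolysis of an alkenyloxirane, in which zerovalent palladium ionises the allylic C16–O bond, the palladium formate loses CO2 and hydride is delivered to C16, the allyl terminus remote from the formyl group, so C17–OH keeps its configuration and the conjugated E-enal (the thermodynamic isomer) is retained.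

**Step 11**
Reactants: 15 di-tert-butyl (S)-2-[(1R,3E,7E,11E)-4-formyl-1-hydroxy-8,12,16-trimethylheptadeca-3,7,11,15-tetraen-1-yl]butanedioate
Product: 17 (S)-2-[(1R,3E,7E,11E)-4-formyl-8,12,16-trimethyl-1-(triethylsilyloxy)heptadeca-3,7,11,15-tetraen-1-yl]butanedioic acid, via tris(triethylsilyl) derivative 16 (not isolated)
Conditions: Et3SiOTf (6 equiv), 2,6-lutidine (10 equiv), CH2Cl2, −78 °C to rt; then pH 5 NaH2PO4 buffer/THF, 0 °C
Reagents that add atoms: triethylsilyl trifluoromethanesulfonate, CC[Si](CC)(CC)OS(=O)(=O)C(F)(F)F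
Why: The silyl triflate first silylates C17–OH and then turns each tert-butyl ester into a silyl ester with loss of isobutene (lutidine-buffered Lewis-acid cleavage of tert-butyl esters); only the labile silyl esters hydrolyse on buffered work-up, so no hydroxide meets the enal and no free γ-hydroxy acid appears that could lactonise.

**Step 12**
Reactants: 17 (S)-2-[(1R,3E,7E,11E)-4-formyl-8,12,16-trimethyl-1-(triethylsilyloxy)heptadeca-3,7,11,15-tetraen-1-yl]butanedioic acid
Product: 18 (S)-3-[(1R,3E,7E,11E)-4-formyl-8,12,16-trimethyl-1-(triethylsilyloxy)heptadeca-3,7,11,15-tetraen-1-yl]oxolane-2,5-dione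
Conditions: N,N′-dicyclohexylcarbodiimide (1.1 equiv), CH2Cl2, 0 °C to rt; filter
Reagents that add atoms: none
Why: Carbodiimide cyclodehydration of a 1,2-dicarboxylic acid closes the five-membered anhydride under neutral conditions (one carboxyl attacks the O-acylisourea of the other), with no base present to epimerise C18.

**Step 13**
Reactants: 18 (S)-3-[(1R,3E,7E,11E)-4-formyl-8,12,16-trimethyl-1-(triethylsilyloxy)heptadeca-3,7,11,15-tetraen-1-yl]oxolane-2,5-dione
Product: 19 (S)-3-[(1R,3E,7E,11E)-4-formyl-1-hydroxy-8,12,16-trimethylheptadeca-3,7,11,15-tetraen-1-yl]oxolane-2,5-dione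
Conditions: HF·pyridine, THF, 0 °C (polypropylene vessel); cold pH 7 buffer work-up, rapid chromatography
Reagents that add atoms: none
Why: Fluoride cleavage of the triethylsilyl ether under acidic, non-nucleophilic conditions at low temperature frees C17–OH while keeping it protonated, which should hold back acyl transfer from the neighbouring anhydride.

**Compound list**

1 | di-tert-butyl fumarate | CC(C)(C)OC(=O)/C=C/C(=O)OC(C)(C)C | starting material
2 | (E)-3-(tert-butyldimethylsilyloxy)prop-1-enylboronic acid pinacol ester | CC(C)(C)[Si](C)(C)OC/C=C/B1OC(C)(C)C(C)(C)O1 | starting material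
3 | di-tert-butyl (S)-2-[(E)-3-(tert-butyldimethylsilyloxy)prop-1-en-1-yl]butanedioate | CC(C)(C)[Si](C)(C)OC/C=C/[C@H](CC(=O)OC(C)(C)C)C(=O)OC(C)(C)C | intermediate
4 | di-tert-butyl (S)-2-[(E)-3-hydroxyprop-1-en-1-yl]butanedioate | OC/C=C/[C@H](CC(=O)OC(C)(C)C)C(=O)OC(C)(C)C | intermediate
5 | di-tert-butyl (S)-2-[(2S,3S)-3-(hydroxymethyl)oxiran-2-yl]butanedioate | OC[C@@H]1O[C@H]1[C@H](CC(=O)OC(C)(C)C)C(=O)OC(C)(C)C | intermediate
6 | (2E,6E)-farnesyl bromide | CC(C)=CCC/C(C)=C/CC/C(C)=C/CBr | starting material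
7 | tert-butyl (4E,8E)-5,9,13-trimethyltetradeca-4,8,12-trienoate | CC(C)=CCC/C(C)=C/CC/C(C)=C/CCC(=O)OC(C)(C)C | intermediate
8 | (4E,8E)-5,9,13-trimethyltetradeca-4,8,12-trien-1-ol | CC(C)=CCC/C(C)=C/CC/C(C)=C/CCCO | intermediate
9 | (6E,10E)-14-iodo-2,6,10-trimethyltetradeca-2,6,10-triene | CC(C)=CCC/C(C)=C/CC/C(C)=C/CCCI | intermediate
10 | [(4E,8E)-5,9,13-trimethyltetradeca-4,8,12-trien-1-yl]triphenylphosphonium iodide | CC(C)=CCC/C(C)=C/CC/C(C)=C/CCC[P+](c1ccccc1)(c1ccccc1)c1ccccc1.[I-] | intermediate
11 | [(4E,8E)-5,9,13-trimethyltetradeca-4,8,12-trien-1-ylidene]triphenyl-λ5-phosphane | CC(C)=CCC/C(C)=C/CC/C(C)=C/CCC=P(c1ccccc1)(c1ccccc1)c1ccccc1 | intermediate (not isolated)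
12 | (5E,9E)-6,10,14-trimethyl-2-(triphenyl-λ5-phosphanylidene)pentadeca-5,9,13-trienal | CC(C)=CCC/C(C)=C/CC/C(C)=C/CCC(C=O)=P(c1ccccc1)(c1ccccc1)c1ccccc1 | intermediate
13 | di-tert-butyl (S)-2-[(2S,3R)-3-formyloxiran-2-yl]butanedioate | O=C[C@@H]1O[C@H]1[C@H](CC(=O)OC(C)(C)C)C(=O)OC(C)(C)C | intermediate (not isolated)
14 | di-tert-butyl (S)-2-{(2S,3S)-3-[(1E,5E,9E)-2-formyl-6,10,14-trimethylpentadeca-1,5,9,13-tetraen-1-yl]oxiran-2-yl}butanedioate | CC(C)=CCC/C(C)=C/CC/C(C)=C/CC/C(C=O)=C\[C@@H]1O[C@H]1[C@H](CC(=O)OC(C)(C)C)C(=O)OC(C)(C)C | intermediate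
15 | di-tert-butyl (S)-2-[(1R,3E,7E,11E)-4-formyl-1-hydroxy-8,12,16-trimethylheptadeca-3,7,11,15-tetraen-1-yl]butanedioate | CC(C)=CCC/C(C)=C/CC/C(C)=C/CC/C(C=O)=C\C[C@@H](O)[C@H](CC(=O)OC(C)(C)C)C(=O)OC(C)(C)C | intermediate
16 | bis(triethylsilyl) (S)-2-[(1R,3E,7E,11E)-4-formyl-8,12,16-trimethyl-1-(triethylsilyloxy)heptadeca-3,7,11,15-tetraen-1-yl]butanedioate | CC(C)=CCC/C(C)=C/CC/C(C)=C/CC/C(C=O)=C\C[C@@H](O[Si](CC)(CC)CC)[C@H](CC(=O)O[Si](CC)(CC)CC)C(=O)O[Si](CC)(CC)CC | intermediate (not isolated)
17 | (S)-2-[(1R,3E,7E,11E)-4-formyl-8,12,16-trimethyl-1-(triethylsilyloxy)heptadeca-3,7,11,15-tetraen-1-yl]butanedioic acid | CC(C)=CCC/C(C)=C/CC/C(C)=C/CC/C(C=O)=C\C[C@@H](O[Si](CC)(CC)CC)[C@H](CC(=O)O)C(=O)O | intermediate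
18 | (S)-3-[(1R,3E,7E,11E)-4-formyl-8,12,16-trimethyl-1-(triethylsilyloxy)heptadeca-3,7,11,15-tetraen-1-yl]oxolane-2,5-dione | CC(C)=CCC/C(C)=C/CC/C(C)=C/CC/C(C=O)=C\C[C@@H](O[Si](CC)(CC)CC)[C@@H]1CC(=O)OC1=O | intermediate
19 | (S)-3-[(1R,3E,7E,11E)-4-formyl-1-hydroxy-8,12,16-trimethylheptadeca-3,7,11,15-tetraen-1-yl]oxolane-2,5-dione | CC(C)=CCC/C(C)=C/CC/C(C)=C/CC/C(C=O)=C\C[C@@H](O)[C@@H]1CC(=O)OC1=O | target

**Step count**

Total: 13 steps. Longest linear sequence: 10 steps (4–8, then 9–13); the succinate arm contributes steps 1–3.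

**Steps most likely to fail**

Step 10. Hydride may be delivered to the wrong allyl terminus or to the enal itself, the phosphine may add to the aldehyde, and the freed C17 hydroxyl may close onto the C20 ester. The fallback moves the palladium hydrogenolysis to a plain vinyloxirane and brings in the enal afterwards. It sets out from epoxy aldehyde 13 (using ylide 12) and comes back at 15. Aldehyde 13 is methylenated (Ph3P=CH2 from Ph3PCH3Br/KN(SiMe3)2, THF, −78 °C) to di-tert-butyl (S)-2-[(2S,3S)-3-ethenyloxiran-2-yl]butanedioate F1. The same Pd2(dba)3·CHCl3/n-Bu3P/HCO2H–Et3N conditions, applied to this parent substrate class, should place hydride on the internal allylic carbon C16 and give di-tert-butyl (S)-2-[(R)-1-hydroxybut-3-en-1-yl]butanedioate F2. Ozonolysis of the terminal alkene (O3, CH2Cl2, −78 °C; PPh3), done before any polyene is present, should give di-tert-butyl (S)-2-[(R)-1-hydroxy-3-oxopropyl]butanedioate F3, and Wittig reaction of F3 with 12 (toluene, 50 °C) should give 15.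

Step 13. An anhydride acyl group may migrate onto the freed C17 hydroxyl (ring-opening to the γ-lactone acid), or fluoride or water may open the anhydride during desilylation. The fallback replaces the silyl ether by an allyl carbonate that is removed without fluoride or base. It sets out from 15 and comes back at 19. Compound 15 is acylated (allyl chloroformate, pyridine, CH2Cl2, 0 °C) to di-tert-butyl (S)-2-[(1R,3E,7E,11E)-1-(allyloxycarbonyloxy)-4-formyl-8,12,16-trimethylheptadeca-3,7,11,15-tetraen-1-yl]butanedioate F4. Me3SiOTf/2,6-lutidine converts the esters to the bis(trimethylsilyl) ester F5 (not isolated), which on buffered work-up gives the corresponding butanedioic acid F6. N,N′-Dicyclohexylcarbodiimide closes the allyl carbonate anhydride F7. Pd(PPh3)4 (catalytic) with 5,5-dimethylcyclohexane-1,3-dione in THF at rt then removes the carbonate under neutral to slightly acidic conditions to give 19.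

Step 1. Transmetalation may be slow and lose the boronate to protodeboronation, enantioface discrimination may be insufficient, or the aqueous base may erode configuration at the allylic, ester-activated C18–H. The fallback gives up catalytic control of C18 and lets the tartrate-controlled epoxidation turn the two enantiomers into separable diastereomers. It sets out from 1 and 2 and comes back at 5. Addition with [Rh(OH)(cod)]2 in dioxane/H2O gives racemic di-tert-butyl 2-[(E)-3-(tert-butyldimethylsilyloxy)prop-1-en-1-yl]butanedioate F8, and HF·pyridine gives racemic di-tert-butyl 2-[(E)-3-hydroxyprop-1-en-1-yl]butanedioate F9. Epoxidation under the conditions of step 3 should convert both enantiomers to (2S,3S)-oxiranes, namely 5 and its C18 epimer di-tert-butyl (R)-2-[(2S,3S)-3-(hydroxymethyl)oxiran-2-yl]butanedioate F10, which are separated by chromatography.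

**Further compounds**

F1 | step 10 | di-tert-butyl (S)-2-[(2S,3S)-3-ethenyloxiran-2-yl]butanedioate | C=C[C@@H]1O[C@H]1[C@H](CC(=O)OC(C)(C)C)C(=O)OC(C)(C)C
F2 | step 10 | di-tert-butyl (S)-2-[(R)-1-hydroxybut-3-en-1-yl]butanedioate | C=CC[C@@H](O)[C@H](CC(=O)OC(C)(C)C)C(=O)OC(C)(C)C
F3 | step 10 | di-tert-butyl (S)-2-[(R)-1-hydroxy-3-oxopropyl]butanedioate | O=CC[C@@H](O)[C@H](CC(=O)OC(C)(C)C)C(=O)OC(C)(C)C
F4 | step 13 | di-tert-butyl (S)-2-[(1R,3E,7E,11E)-1-(allyloxycarbonyloxy)-4-formyl-8,12,16-trimethylheptadeca-3,7,11,15-tetraen-1-yl]butanedioate | CC(C)=CCC/C(C)=C/CC/C(C)=C/CC/C(C=O)=C\C[C@@H](OC(=O)OCC=C)[C@H](CC(=O)OC(C)(C)C)C(=O)OC(C)(C)C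
F5 | step 13 | bis(trimethylsilyl) (S)-2-[(1R,3E,7E,11E)-1-(allyloxycarbonyloxy)-4-formyl-8,12,16-trimethylheptadeca-3,7,11,15-tetraen-1-yl]butanedioate | CC(C)=CCC/C(C)=C/CC/C(C)=C/CC/C(C=O)=C\C[C@@H](OC(=O)OCC=C)[C@H](CC(=O)O[Si](C)(C)C)C(=O)O[Si](C)(C)C
F6 | step 13 | (S)-2-[(1R,3E,7E,11E)-1-(allyloxycarbonyloxy)-4-formyl-8,12,16-trimethylheptadeca-3,7,11,15-tetraen-1-yl]butanedioic acid | CC(C)=CCC/C(C)=C/CC/C(C)=C/CC/C(C=O)=C\C[C@@H](OC(=O)OCC=C)[C@H](CC(=O)O)C(=O)O
F7 | step 13 | allyl (1R,3E,7E,11E)-1-[(S)-2,5-dioxooxolan-3-yl]-4-formyl-8,12,16-trimethylheptadeca-3,7,11,15-tetraen-1-yl carbonate | CC(C)=CCC/C(C)=C/CC/C(C)=C/CC/C(C=O)=C\C[C@@H](OC(=O)OCC=C)[C@@H]1CC(=O)OC1=O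
F8 | step 1 | racemic di-tert-butyl 2-[(E)-3-(tert-butyldimethylsilyloxy)prop-1-en-1-yl]butanedioate | CC(C)(C)[Si](C)(C)OC/C=C/C(CC(=O)OC(C)(C)C)C(=O)OC(C)(C)C
F9 | step 1 | racemic di-tert-butyl 2-[(E)-3-hydroxyprop-1-en-1-yl]butanedioate | OC/C=C/C(CC(=O)OC(C)(C)C)C(=O)OC(C)(C)C
F10 | step 1 | di-tert-butyl (R)-2-[(2S,3S)-3-(hydroxymethyl)oxiran-2-yl]butanedioate | OC[C@@H]1O[C@H]1[C@@H](CC(=O)OC(C)(C)C)C(=O)OC(C)(C)C
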